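## Structural features

Locants: ring A (cyclohexanone) is C1 (CH that bears the side chain), C2 (CH–O–isovaleryl), C3 (C=O), C4 (C–CH3), C5 (CH) and C6 (CH2). The side chain is C7 (quaternary), C14 (oxirane CH2 on C7), C8 (C=O), C9=C10 (E) and C11 (C(CH3)2OOH). β is the face of ring A that carries C7, α the other face.

The compound is a bisabolane. Ring A is fused at C4–C5 to oxirane B (β) and is joined through the single bond C1–C7 to the 2,2-disubstituted oxirane C (C7–O–C14).

There are five stereocentres, (1R,2S,4S,5S,7S). C1 and C2 are vicinal and trans (side chain β, ester α, both equatorial). C4 and C5 carry their oxygen on the β face. The quaternary C7 stands next to C1 on a freely rotating bond.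

The fragile groups are:
- the tertiary allylic hydroperoxide
- the two α,β-epoxy ketones
- the epimerisable, migration-prone α-acyloxy ketone at C2/C3
- the C8–C10 enone

The late steps therefore tolerate no base, nucleophile, reductant or strong acid.

The real difficulty is stereochemical, in two places. Oxirane B is cis to the side chain, against the axial, anti attack that peroxide anions make on 5-substituted cyclohexenones. C7 has to be set in an open chain whose less hindered alkene face (the one flanked by C6H2) leads to the wrong epimer.

The key step exploits the fact that each oxirane hangs directly on a ketone carbon (C4 on C3, C7 on C8). C3–C4=C5 and C8–C7=C14 are two allylic alcohol retrons in one molecule. Carbinols at C3 and C8 can close oxiranes B and C together and can then be erased as the two ketones.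

## Logic of the disconnections

**15 to 14.**
- Cut: the C11–O bond. The alkene returns from C9=C10 to C10=C11 and one hydrogen returns to C9.
- Reason: the hydroperoxide is the most fragile group and must come last, and a γ-hydroperoxy enone is the retron of a Schenck ene reaction.
- Gain: one O2 unit is removed and no peroxide has to be carried.
- Demand: singlet oxygen must meet a single electron-rich alkene and must take its hydrogen from C9, not from the methyl groups.

**14 to 12.**
- Cut: no skeletal bond. The π bonds of C3=O and C8=O are exchanged for C–H and O–H.
- Reason: only carbinols at C3 and C8 can steer the oxirane closures.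
- Gain: the move adds two stereocentres in the backward direction, which is unusual. It buys control over three others, and both added centres vanish again in one oxidation.
- Demand: a neutral oxidant that leaves two oxiranes, the ester and a β,γ-unsaturated ketone unchanged.

**12 to 10 and 11.**
- Cut: C10=C11.
- Reason: the trisubstituted alkene would compete for the epoxidation catalyst as a homoallylic alkene, so it is introduced after the oxiranes.
- Gain: the chain end becomes a plain vinyl group.
- Demand: a metathesis that touches only the monosubstituted alkene.

**10 to 8 (key).**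
- Cut: the four bonds C4–O, C5–O, C7–O and C14–O.
- Reason: both oxiranes are allylic to a carbinol and can be closed by the same catalyst in the same flask.
- Gain: two rings and three stereocentres (C4, C5, C7) disappear.
- Demand: O3 must be β, C8 must be R, and the third alkene must stay inert.

**8 to 7.**
- Cut: C3–H.
- Reason: axial hydride delivery to the enone gives the equatorial β-carbinol.
- Gain: one stereocentre.
- Demand: 1,2-reduction without loss or shift of the ester.

**7 to 4 and 5.**
- Cut: C8–C9.
- Reason: this union joins the chain and sets C8, the only stereocentre that comes from an external source.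
- Gain: three carbons and one stereocentre.
- Demand: an allyl donor that distinguishes the aldehyde from the ketone and the ester and obeys a chiral catalyst.

**4 to 3.**
- Cut: the C8=O bond (three C–H bonds restored).
- Reason: the isopropenyl methyl group is the only allylic position on an electron-rich alkene.
- Gain: the side chain becomes that of the terpene.
- Demand: allylic oxidation that spares the enone.

**3 to 1 and 2.**
- Cut: C2–O.
- Reason: C2 is the only enolisable position of the enone, and the trans ester is the stable epimer.
- Gain: both partners are commercial, and C1 comes from the chiral pool.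
- Demand: direct transfer of the carboxylate to C2.

## Other disconnections considered

**Alternative 1:** (the first that comes to mind) cut the same four oxirane C–O bonds at the ketone oxidation level.
- Forward: (R)-carvone is taken through 4 to the cross-conjugated bis-enone A1. Both enones are then epoxidised with alkaline peroxide (twofold Weitz–Scheffer epoxidation) to give A2.
- Ground, ring: the hydroperoxide anion adds to C5 along the axial trajectory anti to the C1 substituent, so oxirane B would form on the α face.
- Ground, C7: this centre is fixed when the C7 enolate closes on the peroxide oxygen. With C1–H eclipsing the enolate to relieve A(1,3) strain, the open face is the one flanked by C6H2, which gives 7R.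
- Ground, conditions: the base also threatens the C2 ester and moves the β,γ-alkene into conjugation.
- A2 would therefore be the 4,5,7-tris-epimer of 14.

**Alternative 2:** cut C1–C7, with C1 as the β-carbon of a C3 enone and C7 as the α-carbon of the C8 ketone (C3 and C8 are 1,5-related).
- Forward: a phosphine-catalysed cross Rauhut–Currier union of the 2-acyloxy enone A3 with the vinyl ketone A4 gives A5.
- Ground, ring oxidation level: an acceptor that already holds C4=C5 is the keto tautomer of a 3-methylcatechol monoester and would aromatise. A3 must therefore be saturated at C4–C5. The alkene then has to be introduced later, next to two other enolisable sites, before the ring can be reduced, epoxidised and reoxidised.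
- Ground, the union itself: A3 is β-substituted and α-oxygenated, hence a poor acceptor next to self-coupling of A4, and nothing controls C1 or C7 in the absolute sense.
- The plan costs at least four more steps and solves neither hard stereocentre.

**Alternative 3:** cut C2–O and C5–O together as one molecule of O2.
- Forward: the kinetic enolate of carvone is O-acylated to the cross-conjugated dienyl isovalerate A6, and singlet oxygen adds [4+2] across C2 and C5 to give the endoperoxide A7.
- In A7 the enol ester carbon C4 attacks the peroxide oxygen on C5 while the acyl group moves from O3 to the oxygen on C2. This gives A8 by isomerisation.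
- Ground: the plan is atom-economical, but both oxygen atoms of a suprafacial adduct lie on one ring face, and that face is anti to the C1 substituent. A8 would have the right ester but oxirane B on the α face.
- The target holds the C2 and C5 oxygens on opposite faces, which this mechanism cannot deliver.

Key step: step 5

Remark: the sense of induction in step 3 is assigned by analogy with aryl and alkenyl aldehydes, whose Re face is attacked under the (R)-configured phosphoric acid.

## Steps

Step 1
Reactants: 1 (R)-(−)-carvone; 2 3-methylbutanoic acid
Product: 3 2α-isovaleryloxy enone (carvone with the ester at C2 trans to the C1 isopropenyl group)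
Conditions: Mn(OAc)3·2H2O (3 equiv), 2 (15 equiv), benzene, reflux, Dean–Stark
Reagents that add atoms: none
Why: α'-Acyloxylation of an enone with Mn(OAc)3: the enolate of trivalent manganese can form only toward C2, is oxidised there, and takes up the carboxylate that the excess of 2 has placed on the metal. The ester enters anti to the isopropenyl group and C2 stays epimerisable, so the trans-diequatorial 2α isomer should prevail.

Step 2
Reactants: 3 2α-isovaleryloxy enone
Product: 4 C8 enal (isopropenyl CH3 turned into CHO)
Conditions: SeO2 (1.2 equiv), 1,4-dioxane, 70 °C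
Reagents that add atoms: selenium dioxide O=[Se]=O
Why: Allylic oxidation with SeO2 (ene reaction, [2,3]-sigmatropic shift, then oxidation of the allylic alcohol) attacks the only electron-rich alkene. The CH3 group should react ahead of the hindered tertiary C1–H, and the methyl group on the enone is deactivated.

Step 3
Reactants: 4 C8 enal; 5 2-allyl-4,4,5,5-tetramethyl-1,3,2-dioxaborolane
Product: 7 (8R)-homoallylic alcohol, via O-boryl adduct 6 (not isolated)
Conditions: (R)-3,3'-bis(2,4,6-triisopropylphenyl)-1,1'-binaphthalene-2,2'-diyl hydrogen phosphate (5 mol %), 4 Å MS, toluene, −30 °C; then H2O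
Reagents that add atoms: none
Why: Phosphoric-acid-catalysed allylboration through a closed six-membered chair; the (R)-acid directs the allyl group to the Re face of alkenyl aldehydes, which corresponds to 8R. The pinacol boronate should not add to the ring ketone or the ester at this temperature.

Step 4
Reactants: 7 (8R)-homoallylic alcohol
Product: 8 3β,8-diol (bis-allylic alcohol)
Conditions: NaBH4, CeCl3·7H2O, MeOH, −78 °C
Reagents that add atoms: none
Why: Luche reduction: 1,2-selective hydride delivery along the axial (α) trajectory gives the equatorial 3β-carbinol, cis to the side chain, as carvone gives cis-carveol. The low temperature should keep the ester on O2.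

Step 5
Reactants: 8 3β,8-diol
Product: 10 4β,5β:7,14-bis-epoxy diol (7S,8R), via ring monoepoxide 9 (not isolated)
Conditions: VO(acac)2 (5 mol %), t-BuOOH (2.3 equiv, decane), CH2Cl2, 0 °C
Reagents that add atoms: tert-butyl hydroperoxide CC(C)(C)OO
Why: Known reaction type: VO(acac)2/t-BuOOH epoxidation of allylic alcohols, run here on two allylic alcohol units of one molecule. t-BuOOH turns the precatalyst into an alkoxide of pentavalent vanadium, each carbinol of 8 exchanges onto the metal beside an η2-bound tert-butyl peroxide, and the activated oxygen passes to the neighbouring alkene in a concerted, syn, spiro transition state, so each oxirane closes by forming both C–O bonds on one alkene face. Oxirane B: the pseudo-equatorial 3β-alkoxide reaches only the β face of C4=C5, which sets C4 and C5 syn to O3 and hence cis to the side chain, the closest model being cis-carveol. Oxirane C: the vanadate prefers an O–C8–C7=C14 dihedral angle near 50°, and A(1,2) strain between C1 on C7 and the C9 methylene leaves only the rotamer in which C8–H eclipses C7–C1, so 8R is translated into 7S (erythro product), as for 2-substituted secondary allylic alcohols in general. The trisubstituted ring alkene should react first (9) and the 1,1-disubstituted alkene second. Chemoselectivity is needed against the terminal vinyl group and is secured because that alkene is monosubstituted and only homoallylic to O8, while the ester is no ligand and neutral conditions at 0 °C should leave it on O2. The step closes two rings and sets three of the five stereocentres, including the two that resist undirected reagents.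

Step 6
Reactants: 10 bis-epoxy diol; 11 2-methylbut-2-ene
Product: 12 prenyl bis-epoxy diol (vinyl group turned into CH=C(CH3)2)
Conditions: second-generation Hoveyda–Grubbs catalyst (5 mol %), 11 (excess), CH2Cl2, 40 °C
Reagents that add atoms: none
Why: Cross metathesis of a terminal alkene with 2-methylbut-2-ene, the standard way to turn an allyl into a prenyl group. No other alkene is left in 10, and alcohols, oxiranes and esters are tolerated by the ruthenium carbene.

Step 7
Reactants: 12 prenyl bis-epoxy diol
Product: 14 bis-epoxy diketone, via 8-oxo carbinol 13 (not isolated)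
Conditions: Dess–Martin periodinane (3 equiv), NaHCO3, CH2Cl2, 0 °C
Reagents that add atoms: none
Why: Dess–Martin oxidation of epoxy alcohols to epoxy ketones under buffered, non-nucleophilic conditions erases both directing carbinols in one flask. The buffer should keep the C10=C11 alkene out of conjugation and C2 in its stable equatorial configuration.

Step 8
Reactants: 14 bis-epoxy diketone
Product: 15 target CNP0131119.2
Conditions: O2, tetraphenylporphyrin (1 mol %), visible light, CH2Cl2, −20 °C
Reagents that add atoms: dioxygen O=O
Why: Schenck ene reaction: singlet oxygen attacks the only electron-rich alkene, bonds to C11 and takes a hydrogen from C9, which gives the tertiary hydroperoxide and the E enone. Abstraction from C9 should be favoured because these C–H bonds are allylic and α to C8=O and the new alkene becomes conjugated; no stereocentre is formed or touched.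

## Compound list

1 | (R)-(−)-carvone, (5R)-2-methyl-5-(prop-1-en-2-yl)cyclohex-2-en-1-one | CC(=C)[C@@H]1CC=C(C)C(=O)C1 | starting material
2 | 3-methylbutanoic acid (isovaleric acid) | CC(C)CC(=O)O | starting material
3 | (1S,6S)-3-methyl-2-oxo-6-(prop-1-en-2-yl)cyclohex-3-en-1-yl 3-methylbutanoate (ester 2α, trans to the side chain) | CC(C)CC(=O)O[C@@H]1C(=O)C(C)=CC[C@H]1C(C)=C | intermediate
4 | (1S,6S)-3-methyl-2-oxo-6-(3-oxoprop-1-en-2-yl)cyclohex-3-en-1-yl 3-methylbutanoate (C8 enal) | CC(C)CC(=O)O[C@@H]1C(=O)C(C)=CC[C@H]1C(=C)C=O | intermediate
5 | 2-allyl-4,4,5,5-tetramethyl-1,3,2-dioxaborolane | C=CCB1OC(C)(C)C(C)(C)O1 | starting material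
6 | O8-(pinacolatoboryl) derivative of 7 | CC(C)CC(=O)O[C@@H]1C(=O)C(C)=CC[C@H]1C(=C)[C@H](OB2OC(C)(C)C(C)(C)O2)CC=C | intermediate
7 | (1S,6S)-6-[(3R)-3-hydroxyhexa-1,5-dien-2-yl]-3-methyl-2-oxocyclohex-3-en-1-yl 3-methylbutanoate (8R) | CC(C)CC(=O)O[C@@H]1C(=O)C(C)=CC[C@H]1C(=C)[C@H](O)CC=C | intermediate
8 | (1S,2S,6S)-2-hydroxy-6-[(3R)-3-hydroxyhexa-1,5-dien-2-yl]-3-methylcyclohex-3-en-1-yl 3-methylbutanoate (3β-OH, 8R) | CC(C)CC(=O)O[C@@H]1[C@@H](O)C(C)=CC[C@H]1C(=C)[C@H](O)CC=C | intermediate
9 | 8 with a 4β,5β-oxirane syn to the 3β-OH; C7=C14 still an alkene | CC(C)CC(=O)O[C@@H]1[C@@H](O)[C@@]2(C)O[C@H]2C[C@H]1C(=C)[C@H](O)CC=C | intermediate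
10 | 4β,5β:7,14-bis-epoxide of 8, (7S,8R), 3β-OH, 2α-isovalerate, terminal vinyl group | CC(C)CC(=O)O[C@@H]1[C@@H](O)[C@@]2(C)O[C@H]2C[C@H]1[C@@]1([C@H](O)CC=C)CO1 | intermediate
11 | 2-methylbut-2-ene | CC=C(C)C | starting material
12 | 10 with the vinyl group replaced by CH=C(CH3)2 (C10=C11) | CC(C)CC(=O)O[C@@H]1[C@@H](O)[C@@]2(C)O[C@H]2C[C@H]1[C@@]1([C@H](O)CC=C(C)C)CO1 | intermediate
13 | 12 with C8 oxidised to the ketone, 3β-OH still present | CC(C)CC(=O)O[C@@H]1[C@@H](O)[C@@]2(C)O[C@H]2C[C@H]1[C@@]1(C(=O)CC=C(C)C)CO1 | intermediate
14 | bis-epoxy diketone (1R,2S,4S,5S,7S) with the side chain C8(=O)–CH2–CH=C(CH3)2 | CC(C)CC(=O)O[C@@H]1C(=O)[C@@]2(C)O[C@H]2C[C@H]1[C@@]1(C(=O)CC=C(C)C)CO1 | intermediate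
15 | CNP0131119.2, (1R,2S,4S,5S,7S,9E)-hydroperoxide | CC(C)CC(=O)O[C@@H]1C(=O)[C@@]2(C)O[C@H]2C[C@H]1[C@@]1(C(=O)/C=C/C(C)(C)OO)CO1 | target

## Step count and least certain steps

Total step count: 8. Longest linear sequence: 8 (1 to 15).

**Step 5 (key step).**
- Most likely failures: erosion of the facial selectivity at C7, because the large ring substituent on C7 or a second contact of the metal with O3 may disturb the preferred rotamer; oxidation of a carbinol to the enone on vanadium; shift of the acyl group from O2 to O3.
- Fallback (reagent control at C7 with no C8 stereocentre), from 4 back to 14.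
- Luche reduction of 4 reduces aldehyde and ketone together to the primary/secondary diol F1.
- Katsuki–Sharpless epoxidation of F1 with Ti(OiPr)4, D-(−)-diisopropyl tartrate and t-BuOOH gives the side-chain epoxy alcohol F2. This tartrate delivers the (R)-2-substituted glycidol series, which corresponds to 7S in the target.
- VO(acac)2/t-BuOOH then closes oxirane B to give the bis-epoxy diol F3.
- Dess–Martin oxidation gives the keto aldehyde F4.
- 2-(2-Methylbut-3-en-2-yl)-4,4,5,5-tetramethyl-1,3,2-dioxaborolane adds with allyl inversion to the aldehyde only, giving the prenyl carbinol F5 as an inconsequential C8 mixture.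
- A second Dess–Martin oxidation leads to 14.

**Step 8.**
- Most likely failures: poor regioselectivity of hydrogen abstraction, because the perepoxide can also take a methyl hydrogen and place the oxygen on C10; and drift of the β,γ-alkene into conjugation before it reacts.
- Fallback (the peroxide is brought in intact by metathesis), from 10 back to 15.
- Dess–Martin oxidation of 10 gives the allyl diketone F6.
- Catalytic Et3N moves the alkene into conjugation to give the (E)-propenyl ketone F7.
- Cross metathesis with triethyl[(2-methylbut-3-en-2-yl)peroxy]silane and the second-generation Hoveyda–Grubbs catalyst gives the silyl peroxide F8.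
- HF·pyridine frees 15.

**Step 1.**
- Most likely failures: attack of manganese-derived radicals on the isopropenyl alkene, transfer of acetate instead of isovalerate, and incomplete trans selectivity.
- Fallback (enolate hydroxylation, then acylation), from 1 back to 3.
- LiN(SiMe3)2 followed by 3-phenyl-2-(phenylsulfonyl)oxaziridine gives the 2α-hydroxy enone F9, by attack anti to the isopropenyl group.
- 3-Methylbutanoyl chloride with pyridine and 4-(dimethylamino)pyridine converts F9 into 3.

**Step 2.**
- Most likely failures: incomplete conversion that stops at the alcohol stage, over-oxidation, and competing attack at C1–H, all common for isopropenyl groups.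
- Fallback (ene-type chlorination, then N-oxide oxidation), from 3 back to 4.
- Hypochlorous acid made from Ca(OCl)2 and solid CO2 in CH2Cl2–H2O gives the allylic chloride F10.
- N-Methylmorpholine N-oxide in MeCN displaces chloride and collapses to 4.

## Further compounds

F1 | step 5 | 2α-isovaleryloxy 3β,8-diol with a primary C8 alcohol | CC(C)CC(=O)O[C@@H]1[C@@H](O)C(C)=CC[C@H]1C(=C)CO
F2 | step 5 | 7,14-epoxy alcohol of F1 (C7 as in the target) | CC(C)CC(=O)O[C@@H]1[C@@H](O)C(C)=CC[C@H]1[C@@]1(CO)CO1
F3 | step 5 | 4β,5β:7,14-bis-epoxy diol with a primary C8 alcohol | CC(C)CC(=O)O[C@@H]1[C@@H](O)[C@@]2(C)O[C@H]2C[C@H]1[C@@]1(CO)CO1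
F4 | step 5 | bis-epoxy 3-keto 8-aldehyde | CC(C)CC(=O)O[C@@H]1C(=O)[C@@]2(C)O[C@H]2C[C@H]1[C@@]1(C=O)CO1
F5 | step 5 | bis-epoxy 3-ketone with a prenyl carbinol at C8 (both C8 epimers) | CC(C)CC(=O)O[C@@H]1C(=O)[C@@]2(C)O[C@H]2C[C@H]1[C@@]1(C(O)CC=C(C)C)CO1
F6 | step 8 | bis-epoxy diketone with an allyl group on C8 | CC(C)CC(=O)O[C@@H]1C(=O)[C@@]2(C)O[C@H]2C[C@H]1[C@@]1(C(=O)CC=C)CO1
F7 | step 8 | bis-epoxy diketone with an (E)-prop-1-enyl group on C8 | CC(C)CC(=O)O[C@@H]1C(=O)[C@@]2(C)O[C@H]2C[C@H]1[C@@]1(C(=O)/C=C/C)CO1
F8 | step 8 | O-triethylsilyl derivative of 15 | CC(C)CC(=O)O[C@@H]1C(=O)[C@@]2(C)O[C@H]2C[C@H]1[C@@]1(C(=O)/C=C/C(C)(C)OO[Si](CC)(CC)CC)CO1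
F9 | step 1 | 2α-hydroxy enone (trans-6-hydroxycarvone) | O[C@@H]1C(=O)C(C)=CC[C@H]1C(C)=C
F10 | step 2 | C8 allylic chloride of 3 | CC(C)CC(=O)O[C@@H]1C(=O)C(C)=CC[C@H]1C(=C)CCl
A1 | alternative 1 | cross-conjugated bis-enone with a prenyl ketone | CC(C)CC(=O)O[C@@H]1C(=O)C(C)=CC[C@H]1C(=C)C(=O)CC=C(C)C
A2 | alternative 1 | 4,5,7-tris-epimer of 14 | CC(C)CC(=O)O[C@@H]1C(=O)[C@]2(C)O[C@@H]2C[C@H]1[C@]1(C(=O)CC=C(C)C)CO1
A3 | alternative 2 | 6-methyl-2-(3-methylbutanoyloxy)cyclohex-2-en-1-one (racemic) | CC(C)CC(=O)OC1=CCCC(C)C1=O
A4 | alternative 2 | 6-methylhepta-1,5-dien-3-one | C=CC(=O)CC=C(C)C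
A5 | alternative 2 | Rauhut–Currier adduct, configuration not controlled | CC(C)CC(=O)OC1C(=O)C(C)CCC1C(=C)C(=O)CC=C(C)C
A6 | alternative 3 | cross-conjugated dienyl isovalerate of carvone | CC(C)CC(=O)OC1=C[C@H](C(C)=C)CC=C1C
A7 | alternative 3 | 2α,5α-endoperoxide of A6 | CC(C)CC(=O)OC1=C(C)[C@H]2C[C@@H](C(C)=C)[C@@H]1OO2
A8 | alternative 3 | 2α-isovaleryloxy 4α,5α-epoxy ketone (oxirane trans to the side chain) | CC(C)CC(=O)O[C@@H]1C(=O)[C@]2(C)O[C@@H]2C[C@H]1C(C)=C
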